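# Proposed synthesis of CNP0460913.1 (compound 39) by a catalytic enantioselective intramolecular Diels–Alder reaction

## The problem

Compound 39 is a seco-cadinane acid built on a trans-fused bicyclo[4.4.0]decane. Ring B (C1–C2–C3–C4=C5–C6) holds a trisubstituted alkene bearing the C15 hydroxymethyl group. Ring A (C6–C7–C8–C9–C10–C1) carries a 1-carboxyvinyl group on C7 (C11 with carboxyl C12 and methylene C13), an ester oxygen on C8 and an exocyclic methylene (C14) on C10.

Four contiguous stereocentres, C1, C6, C7 and C8 (all S), lie on ring A: H1/H6 trans, H6/H7 trans, H7/H8 cis, so the substituents at C1, C6 and C7 are equatorial and only the C8 oxygen is axial. Since all four sit on one six-membered ring, a single suprafacial ring-forming event can set them together, and only their absolute sense needs an outside controller. The fifth stereocentre, C3′ (S) of the 3,4-dihydroxy-2-methylenebutanoyl ester, is too remote to be controlled from the ring and has to come from the chiral pool.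

Several groups are fragile:
- The C12 carboxyl and the C8 oxygen are cis on neighbouring carbons, so a free C8 hydroxyl beside any C12 carboxyl derivative closes to the α-methylene lactone.
- The side-chain diol can expel the C8 alkoxide by lactonising under base.
- Both acrylate units are Michael acceptors.
- The C10 methylene migrates into the ring with strong acid.
- Any C10 carbonyl precursor has the C8 oxygen in the β-position, ready for elimination.

The enabling feature is that the C8 oxygen and C10 are 1,3 on ring A and C7 bears an acyl-derived carbon. This is the pattern of a cyclohexene made from a 1-alkoxy-3-silyloxy diene (C8=C9–C10=C1) and an acyl-activated alkene (C6=C7). The ring B alkene C4=C5 lies in the four-atom bridge that joins C1 to C6, so the same cycloaddition can close ring B.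

## Retrosynthesis

Locants C1–C15 are those defined above; compound numbers are those of the steps.

**39 ⇒ 38 ⇒ 36 (protecting groups; C11–C12).** The acetonide and the C15 silyl ether of 38 are removed together by mild acid, the only medium in which the side-chain ester and the exocyclic alkenes are safe. The carboxyl carbon C12 is cut next, back to enol triflate 36 and carbon monoxide. Making the acid last means no C12 carboxyl derivative ever faces a free C8 hydroxyl; an enol triflate at C11 could only close a four-membered ring. The forward step needs CO insertion to outrun any Heck-type capture by the neighbouring acrylate.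

**36 ⇒ 28 + 34 (C8–O ester bond).** The side chain is brought in intact as acid 34, because its stereocentre cannot be set from the ring; building it on the ring (for instance by a Baylis–Hillman reaction of a C8 acrylate) would give C3′ epimers. The cut removes the remote stereocentre and all side-chain functionality from the bicyclic problem. It asks for acylation of an axial secondary alcohol by a 2-substituted acrylic acid.

**28 ⇒ 27 ⇒ 25 ⇒ 24 ⇒ 23 (C8–O benzyl ether; C11–O triflate; C11–C13; imide).** The enol triflate 27 comes from methyl ketone 25 and this from thioester 24 by adding C13 as a methyl group; 24 comes from imide 23. The acyl carbon that activated the dienophile thus becomes C11. Going through an aldehyde and an alkyne would be no shorter and would put an epimerisable aldehyde beside the β-alkoxy group. The forward sequence needs kinetic enolisation of 25 at the methyl group, not at C7.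

**23 ⇒ 22 ⇒ 21 (C10=C14; C10 carbonyl).** The exocyclic methylene is cut to ketone 22, which is the hydrolysis product of the silyl enol ether in cycloadduct 21. This is done directly after the cycloaddition because the β-alkoxy silyl enol ether is the most acid-labile unit of the route. The methylenation has to be non-basic so that the C8 ether is not eliminated.

**21 ⇒ 20 (C1–C6 and C7–C8; the key cut).** Both rings are opened at once to the achiral, acyclic tetraene imide 20. Cutting only ring A (C7–C8 or C6–C7) would leave a ring B piece whose C1/C6 stereocentres need their own asymmetric synthesis. Cutting only ring B would leave a tetrasubstituted cyclohexane. The double cut removes two rings and four stereocentres. It asks for endo selectivity, for one π-face of C6=C7, and for survival of an electron-rich diene next to a Lewis acid.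

**20 ⇒ 19 ⇒ 11 + 17 (O–Si; C3–C4).** The silyl dienol ether is made last from ketone 19. The chain of 19 is divided at the sp3–sp2 bond C3–C4 into iododienoyl imide 11 and iodo enone 17, which is coupled as its alkylzinc iodide 18. This cut is preferred to alkylating an enone enolate at C1–C2 with a homoallylic iodide (slow, and prone to elimination to a diene). It is also preferred to making C4=C5 by olefination (poor control of a trisubstituted alkene). Here the C4=C5 geometry is inherited with retention from a vinyl iodide. The halves are of similar size and each is four steps from commercial material.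

**11 ⇒ 5 + 10; 5 ⇒ 4 ⇒ 2 ⇒ 1; 10 ⇒ 8 ⇒ 6 (C6=C7; C4–I).** The (E)-alkene C6=C7 is cut by a Wittig reaction between iodo enal 5 and the stabilised ylide 10, made from oxazolidinone 6 through 8. The (Z)-iodide 4 comes from butynediol monoether 2, itself from diol 1, by directed trans-hydroalumination and iodination; this fixes iodine cis to the future C6 and thereby the later cis relation of C3 and C6.

**17 ⇒ 16 ⇒ 14 + 15; 14 ⇒ 13 ⇒ 12 (C–I; C8–O; C9–C10).** The iodide is exchanged back to chloride 16. The enol ether oxygen is cut to ynone 14 and 4-methoxybenzyl alcohol 15 (conjugate addition gives the (E)-β-alkoxy enone directly). The ynone is cut to amide 13 and an ethynyl nucleophile; 13 comes from acid chloride 12.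

**34 ⇒ 33 ⇒ 31 ⇒ 29 (C2′=CH2).** The methylene carbon is removed to give the malic-acid-derived ester 29, through the Mannich base 31 and acrylate 33; the stereocentre of 29 is carried unchanged.

## Roads not taken

**Alternative 1: dienamine closure onto a butenolide.** The cut is C6–C7 of ring A, with C8–O and C12 tied as a lactone. In the forward direction a secondary amine condenses with the aldehyde of cyclohexenecarbaldehyde A1; the ring dienamine adds through its γ-carbon C6 to the β-carbon C7 of the tethered butenolide and gives the tricyclic lactone enal A2.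
- Merits: the cis C7/C8 relation is built into the butenolide; C12 is in place from the start; the conditions are mild and metal-free.
- Weak points: A1 needs two stereocentres (C1 and C8) that are 1,5-related across the flexible C9–C10 linker, so each needs its own asymmetric step. The α- versus γ-reactivity of the dienamine and the trans ring fusion are left to the substrate. A2 is the lactone that the target is not: it must be methylenated at C11, opened, and acylated at C8 while the cis carboxyl is kept from closing again, and the aldehyde must be reduced.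
- Comparison: A2 holds C12 without the four steps (16, 17, 18, 24) that the chosen plan spends on C11–C13. Against this the chosen plan sets all four ring stereocentres in one catalyst-controlled step from achiral 20 and never has a free C8 hydroxyl beside a C12 carboxyl derivative.

**Alternative 2: intramolecular Barbier allylation.** The cut is C7–C8. Indium inserts into the allylic C–Br bond of bromide A3; the allylindium adds through C7 to the C8 aldehyde, the alkene moves to C11=C13 and the alkoxide closes to the cis-fused α-methylene lactone A4.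
- Merits: one operation forms C7–C8 and delivers the complete α-methylene carboxyl unit; the reaction type tolerates water and many functional groups; the cis lactone is its normal outcome.
- Weak points: A3 is a trans-1,6-disubstituted cyclohexene whose C1 and C6 stereocentres need a separate enantioselective synthesis of ring B. The facial course of the closure relative to C6 depends on the substrate. A4 must be saponified (hydroxide can also add to the methylene lactone), the acid protected, and a γ-hydroxy ester acylated that tends to relactonise.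
- Comparison: for the acrylic acid unit this road is clearly shorter and milder than steps 16–18 and 24. The chosen plan has to set against it the simultaneous formation of both rings and all four stereocentres, and the absence of the lactone detour.

**Alternative 3: three-component assembly of ring B.** The cuts are C1–C6, C2–C3 and C4=C5. The enamine of aldehyde A5 adds to nitrodiene A6, the nitronate adds to phosphonoacrylate A7, and an intramolecular Horner–Wadsworth–Emmons reaction closes the nitrocyclohexene ester A8.
- Merits: three small components, an inexpensive amine catalyst, one pot, and robust Michael chemistry that sets C1 and C6 together.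
- Weak points: only ring B is made. The nitro group at C2 has no counterpart in the target and must be removed. A5 must already carry the C7 stereocentre, and its branching slows enamine formation. Ring A still has to be closed with control of C8, the malonate turned into the acrylic acid, and the C15 ester reduced.
- Comparison: the key step of this road is operationally simpler and less sensitive than step 13. The chosen plan has to set against it that nothing remains to be built on the skeleton after the cycloaddition except functional-group changes, and that C7 and C8 are set in the same step as C1 and C6.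

Key step: step 13

Remarks on the chemistry:
- Ester 29 is taken as an article of commerce (it is the acetonide of the methyl 3,4-dihydroxybutanoate derived from (S)-malic acid).
- tBu-box stands for 2,2′-(propane-2,2-diyl)bis[(4R)-4-tert-butyl-4,5-dihydro-1,3-oxazole]. Its (R,R)-form is specified from the square-planar chelate model; should the sense of induction be opposite, the (S,S)-ligand is to be used.
- In the bicyclic compounds the stereodescriptors are given as relations between H1, H6, H7 and H8; the absolute configuration is that of the SMILES in the compound list.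

## Steps

Step 1
Reactants: 1 but-2-yne-1,4-diol
Product: 2 4-[(tert-butyldimethylsilyl)oxy]but-2-yn-1-ol
Conditions: TBSCl, imidazole, DMF, 0 °C → rt (diol in threefold excess)
Reagents that add atoms: tert-butyldimethylsilyl chloride, CC(C)(C)[Si](C)(C)Cl
Why: Statistical monosilylation of a symmetrical diol; the excess of the cheap diol keeps bis-silylation low and is washed out with water.

Step 2
Reactants: 2 4-[(tert-butyldimethylsilyl)oxy]but-2-yn-1-ol
Product: 4 (Z)-4-[(tert-butyldimethylsilyl)oxy]-3-iodobut-2-en-1-ol, via cyclic sodium alkenylalanate 3 (not isolated)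
Conditions: NaAlH2(OCH2CH2OCH3)2 (Red-Al), THF, 0 °C; EtOAc; then I2, −78 → 0 °C
Reagents that add atoms: iodine, II
Why: Alkoxide-directed trans-hydroalumination of the propargylic alcohol puts aluminium on C3 in a five-membered chelate, and iodinolysis with retention gives the iodide cis to CH2OH; keeping the alanate at or below 0 °C avoids loss of silanolate to an allene.

Step 3
Reactants: 4 (Z)-4-[(tert-butyldimethylsilyl)oxy]-3-iodobut-2-en-1-ol
Product: 5 (Z)-4-[(tert-butyldimethylsilyl)oxy]-3-iodobut-2-enal
Conditions: MnO2, CH2Cl2, rt, dark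
Reagents that add atoms: none
Why: Allylic oxidation with MnO2 is neutral and keeps the alkene geometry; the β-iodo enal is used at once.

Step 4
Reactants: 6 1,3-oxazolidin-2-one
Product: 8 3-(2-bromoacetyl)-1,3-oxazolidin-2-one, via lithium 2-oxo-1,3-oxazolidin-3-ide 7 (not isolated)
Conditions: n-BuLi, THF, −78 °C; then BrCH2COBr, −78 → 0 °C
Reagents that add atoms: bromoacetyl bromide, BrCC(Br)=O
Why: N-Acylation of the lithiated oxazolidinone at the acyl bromide, which is far more reactive than the alkyl bromide.

Step 5
Reactants: 8 3-(2-bromoacetyl)-1,3-oxazolidin-2-one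
Product: 10 3-[2-(triphenyl-λ5-phosphanylidene)acetyl]-1,3-oxazolidin-2-one, via phosphonium bromide 9 (not isolated)
Conditions: PPh3, PhMe, rt; then 1 M NaOH (aq), CH2Cl2, 0 °C, brief
Reagents that add atoms: triphenylphosphine, c1ccc(cc1)P(c1ccccc1)c1ccccc1
Why: SN2 quaternisation of the α-bromo imide and deprotonation of the acidic phosphonium salt give the stabilised ylide; the cold, brief biphasic wash spares the imide.

Step 6
Reactants: 5 (Z)-4-[(tert-butyldimethylsilyl)oxy]-3-iodobut-2-enal; 10 3-[2-(triphenyl-λ5-phosphanylidene)acetyl]-1,3-oxazolidin-2-one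
Product: 11 3-[(2E,4Z)-6-[(tert-butyldimethylsilyl)oxy]-5-iodohexa-2,4-dienoyl]-1,3-oxazolidin-2-one
Conditions: CH2Cl2, rt, dark
Reagents that add atoms: none
Why: Wittig reaction of a stabilised ylide gives the (E)-alkene C6=C7; no base is present, so the (Z)-iodoalkene is not isomerised.

Step 7
Reactants: 12 4-chlorobutanoyl chloride
Product: 13 4-chloro-N-methoxy-N-methylbutanamide
Conditions: MeNHOMe·HCl, pyridine, CH2Cl2, 0 °C → rt
Reagents that add atoms: N,O-dimethylhydroxylamine hydrochloride, CNOC.Cl
Why: Acylation of the amine by the acid chloride; the N-methoxy-N-methylamide allows clean mono-addition in step 8.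

Step 8
Reactants: 13 4-chloro-N-methoxy-N-methylbutanamide
Product: 14 6-chlorohex-1-yn-3-one
Conditions: HC≡CMgBr, THF, 0 °C; inverse quench into cold 1 M HCl
Reagents that add atoms: ethynylmagnesium bromide, C#C[Mg]Br
Why: The chelated tetrahedral adduct of the N-methoxy-N-methylamide stops at the ketone stage; the acidic inverse quench keeps the liberated amine from adding to the ynone.

Step 9
Reactants: 14 6-chlorohex-1-yn-3-one; 15 (4-methoxyphenyl)methanol
Product: 16 (E)-6-chloro-1-[(4-methoxybenzyl)oxy]hex-1-en-3-one
Conditions: DABCO (10 mol%), CH2Cl2, 0 °C → rt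
Reagents that add atoms: none
Why: Amine-catalysed oxa-Michael addition of an alcohol to a terminal ynone, which gives the thermodynamically preferred (E)-β-alkoxy enone.

Step 10
Reactants: 16 (E)-6-chloro-1-[(4-methoxybenzyl)oxy]hex-1-en-3-one
Product: 17 (E)-6-iodo-1-[(4-methoxybenzyl)oxy]hex-1-en-3-one
Conditions: NaI, acetone, reflux
Reagents that add atoms: sodium iodide, [Na+].[I-]
Why: Finkelstein exchange at the primary chloride under neutral conditions, driven by precipitation of NaCl.

Step 11
Reactants: 17 (E)-6-iodo-1-[(4-methoxybenzyl)oxy]hex-1-en-3-one; 11 3-[(2E,4Z)-6-[(tert-butyldimethylsilyl)oxy]-5-iodohexa-2,4-dienoyl]-1,3-oxazolidin-2-one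
Product: 19 3-[(2E,4E,10E)-5-{[(tert-butyldimethylsilyl)oxy]methyl}-11-[(4-methoxybenzyl)oxy]-9-oxoundeca-2,4,10-trienoyl]-1,3-oxazolidin-2-one, via alkylzinc iodide 18 (not isolated)
Conditions: Zn dust (activated with BrCH2CH2Br and Me3SiCl), LiCl, THF, 25 °C; then 11, PdCl2(dppf) (5 mol%), THF, rt
Reagents that add atoms: none
Why: Direct zinc insertion into the primary iodide tolerates the ketone, and Negishi coupling joins C3 to C4 with retention at the alkenyl carbon, so the chain C3 ends cis to C6 (descriptor 4E because CH2OSi outranks CH2C); alkylzinc iodides do not attack imides or enones without further activation.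

Step 12
Reactants: 19 3-[(2E,4E,10E)-5-{[(tert-butyldimethylsilyl)oxy]methyl}-11-[(4-methoxybenzyl)oxy]-9-oxoundeca-2,4,10-trienoyl]-1,3-oxazolidin-2-one
Product: 20 3-[(2E,4E,8Z,10E)-9-[(tert-butyldimethylsilyl)oxy]-5-{[(tert-butyldimethylsilyl)oxy]methyl}-11-[(4-methoxybenzyl)oxy]undeca-2,4,8,10-tetraenoyl]-1,3-oxazolidin-2-one
Conditions: TBSOTf, Et3N, CH2Cl2, −78 → 0 °C
Reagents that add atoms: tert-butyldimethylsilyl trifluoromethanesulfonate, CC(C)(C)[Si](C)(C)OS(=O)(=O)C(F)(F)F
Why: Soft enolisation of the only enolisable carbonyl (the C10 ketone, toward C1); silyl triflate and amine give the (Z)-enol silane of acyclic ketones, which places C2 on the outside of the s-cis diene.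

Step 13
Reactants: 20 3-[(2E,4E,8Z,10E)-9-[(tert-butyldimethylsilyl)oxy]-5-{[(tert-butyldimethylsilyl)oxy]methyl}-11-[(4-methoxybenzyl)oxy]undeca-2,4,8,10-tetraenoyl]-1,3-oxazolidin-2-one
Product: 21 trans-fused cycloadduct (cadinane numbering): C7 (2-oxo-1,3-oxazolidin-3-yl)carbonyl, C8 (4-methoxybenzyl)oxy, C9=C10 silyl enol ether with OTBS on C10, C4=C5 with CH2OTBS on C4; H1/H6 trans, H6/H7 trans, H7/H8 cis
Conditions: [Cu((R,R)-tBu-box)](SbF6)2 (10 mol%), CH2Cl2, −20 °C → rt; Et3N, filtration through Et3N-deactivated silica
Reagents that add atoms: none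
Why: The cationic divalent copper centre binds both imide carbonyls in a square-planar chelate, fixes the acyl group s-cis and lowers the LUMO of C6=C7, and the electron-rich diene adds in a concerted, asynchronous [4+2] in which the silyl enol ether terminus C1 bonds ahead to the β-carbon C6 and C8 follows to the α-carbon C7. The closest known reaction type is the bis(oxazoline)–divalent copper catalysed intramolecular Diels–Alder reaction of 2,7,9-trienoyl oxazolidinones, together with the intermolecular additions of 1-oxygenated dienes to acrylimides under the same catalysts. Ring A closes as the six-membered ring of the cycloaddition itself (bonds C1–C6 and C7–C8, suprafacial on both partners), and ring B closes in the same event through C1–C6 as a fused six-membered ring, the four-atom bridge C2–C3–C4=C5 linking the diene terminus to the β-carbon of the dienophile with C3 and C6 already cis on C4=C5. The trans relation H6/H7 is carried over from the (E)-alkene C6=C7, the cis relation between the C8 ether and the C1–C2 bond follows from the two outside substituents of the (1E,3Z)-diene, and the cis relation C7/C8 together with the trans ring fusion follows from the endo position of the chelated acyl group, which forces the bridge exo. The absolute sense comes from the C2-symmetric ligand: in the chelate model the tert-butyl group of the (R,R)-ligand covers the α-Re face of C7, so the diene bonds on the α-Si face, which corresponds to the configuration of 39. The step needs endo over exo selectivity (raised by Lewis-acid complexation of an (E)-acyl dienophile), face selectivity (ligand) and periselectivity (C6=C7 is the only alkene within reach, since addition to C4=C5 would demand a four-membered bridge). The conjugation between C4=C5 and C6=C7 has to be twisted off in the transition state, which intramolecularity, catalyst activation and the very electron-rich diene are relied on to pay for, while the bulky silyl group, the non-coordinating SbF6 counter-ions and low temperature should keep the acid-labile diene intact. Should the addition be stepwise (Mukaiyama–Michael addition at C6, then closure of the copper enolate onto C8), the same two bonds would form.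

Step 14
Reactants: 21 trans-fused cycloadduct with C9=C10 silyl enol ether
Product: 22 C10 ketone (cadinane numbering): C7 (2-oxo-1,3-oxazolidin-3-yl)carbonyl, C8 (4-methoxybenzyl)oxy, C10 oxo, C15 OTBS; H1/H6 trans, H6/H7 trans, H7/H8 cis
Conditions: Bu4NF (1.1 equiv), AcOH (1.5 equiv), THF, −40 → 0 °C
Reagents that add atoms: none
Why: Fluoride cleaves the enol Si–O bond far faster than the alkyl silyl ether, and acetic acid protonates the enolate at C9 before the β-ether at C8 can be lost (E1cB); C1 keeps the more stable trans fusion.

Step 15
Reactants: 22 C10 ketone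
Product: 23 C10 methylene imide (cadinane numbering): C7 (2-oxo-1,3-oxazolidin-3-yl)carbonyl, C8 (4-methoxybenzyl)oxy, C10=CH2, C15 OTBS; stereorelations as in 22
Conditions: Zn, CH2Br2, TiCl4 (preformed reagent), THF/CH2Cl2, 0 °C → rt
Reagents that add atoms: dibromomethane, BrCBr
Why: Takai–Lombardo methylenation; the gem-dimetallic reagent is not basic, so the β-alkoxy ketone is neither enolised nor epimerised, and it leaves imide carbonyls untouched.

Step 16
Reactants: 23 C10 methylene imide
Product: 24 S-ethyl thioester (cadinane numbering): C7 C(=O)SEt, C8 (4-methoxybenzyl)oxy, C10=CH2, C15 OTBS; stereorelations as in 22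
Conditions: EtSH, n-BuLi, THF, 0 °C
Reagents that add atoms: ethanethiol, CCS
Why: Lithium thiolate attacks the exocyclic carbonyl of the N-acyloxazolidinone selectively and is too weakly basic to deprotonate C7.

Step 17
Reactants: 24 S-ethyl thioester
Product: 25 methyl ketone (cadinane numbering): C7 acetyl (C11 carbonyl, C13 methyl), C8 (4-methoxybenzyl)oxy, C10=CH2, C15 OTBS; stereorelations as in 22
Conditions: Me2CuLi (from MeLi and CuI), Et2O, −78 → −40 °C
Reagents that add atoms: lithium dimethylcuprate, [Li+].C[Cu-]C
Why: Lithium dialkylcuprates convert thioesters into ketones without further addition and without enolising the product; the equatorial acyl group at C7 is also the more stable epimer.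

Step 18
Reactants: 25 methyl ketone
Product: 27 enol triflate (cadinane numbering): C7 1-(trifluoromethanesulfonyloxy)vinyl, C8 (4-methoxybenzyl)oxy, C10=CH2, C15 OTBS; stereorelations as in 22, via potassium enolate 26 (not isolated)
Conditions: KN(SiMe3)2, THF, −78 °C (ketone added to base); then PhNTf2, −78 → 0 °C
Reagents that add atoms: N-phenylbis(trifluoromethanesulfonimide), O=S(=O)(N(c1ccccc1)S(=O)(=O)C(F)(F)F)C(F)(F)F
Why: A bulky amide base at low temperature removes a methyl proton, not the hindered tertiary C7–H (kinetic enolisation), and O-sulfonylation traps the terminal enolate as the 2-substituted vinyl triflate.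

Step 19
Reactants: 27 enol triflate
Product: 28 C8 alcohol (cadinane numbering): C7 1-(trifluoromethanesulfonyloxy)vinyl, C8 OH (axial), C10=CH2, C15 OTBS; stereorelations as in 22
Conditions: DDQ, CH2Cl2/pH 7 buffer, 0 °C
Reagents that add atoms: none
Why: Oxidative cleavage of the 4-methoxybenzyl ether by hydride abstraction and hydrolysis; enol triflate, silyl ether and alkenes are inert, and with C11 as an enol triflate the freed hydroxyl has no carboxyl partner for lactonisation.

Step 20
Reactants: 29 methyl 2-[(4S)-2,2-dimethyl-1,3-dioxolan-4-yl]acetate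
Product: 31 methyl 3-(dimethylamino)-2-[(4S)-2,2-dimethyl-1,3-dioxolan-4-yl]propanoate (both C2 epimers), via lithium ester enolate 30 (not isolated)
Conditions: LiN(iPr)2, THF, −78 °C; then CH2=NMe2+ I−, −78 → 0 °C
Reagents that add atoms: dimethylmethyleneiminium iodide, C=[N+](C)C.[I-]
Why: Mannich reaction of the ester enolate with a preformed iminium salt; the enolate is kept at −78 °C so that the β-oxygen of the acetonide is not eliminated, and the new C2 centre is of no consequence because it becomes sp2.

Step 21
Reactants: 31 methyl 3-(dimethylamino)-2-[(4S)-2,2-dimethyl-1,3-dioxolan-4-yl]propanoate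
Product: 33 methyl 2-[(4S)-2,2-dimethyl-1,3-dioxolan-4-yl]prop-2-enoate, via trimethylammonium iodide 32 (not isolated)
Conditions: MeI, MeOH, rt; then NaHCO3 (aq), CH2Cl2, rt
Reagents that add atoms: none
Why: Quaternisation followed by Hofmann-type β-elimination is the standard route to α-methylene esters; the weak base does not move the double bond toward C3′.

Step 22
Reactants: 33 methyl 2-[(4S)-2,2-dimethyl-1,3-dioxolan-4-yl]prop-2-enoate
Product: 34 2-[(4S)-2,2-dimethyl-1,3-dioxolan-4-yl]prop-2-enoic acid
Conditions: LiOH, THF/H2O, 0 °C; then 1 M HCl to pH 4, 0 °C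
Reagents that add atoms: lithium hydroxide, [Li+].[OH-]
Why: Saponification of the methyl ester; the stereocentre is not α to the carbonyl and the cold, mildly acidic work-up spares the acetonide.

Step 23
Reactants: 34 2-[(4S)-2,2-dimethyl-1,3-dioxolan-4-yl]prop-2-enoic acid; 28 C8 alcohol
Product: 36 C8 ester (cadinane numbering): C7 1-(trifluoromethanesulfonyloxy)vinyl, C8 O-acyl with acyl = 2-[(4S)-2,2-dimethyl-1,3-dioxolan-4-yl]prop-2-enoyl, C10=CH2, C15 OTBS; stereorelations as in 22, via mixed trichlorobenzoic anhydride 35 (not isolated)
Conditions: 2,4,6-Cl3C6H2COCl, Et3N, THF, rt; then 28, DMAP, PhMe, rt → 40 °C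
Reagents that add atoms: none
Why: Yamaguchi esterification; the hindered aroyl carbonyl of the mixed anhydride steers the acylpyridinium formation to the acrylic carbonyl, and the acid has no α-hydrogen, so ketene formation and loss of C3′ integrity are excluded.

Step 24
Reactants: 36 C8 ester enol triflate
Product: 38 acrylic acid (cadinane numbering): C7 1-carboxyvinyl, C8 O-acyl as in 36, C10=CH2, C15 OTBS; stereorelations as in 22, via mixed acetic anhydride 37 (not isolated)
Conditions: Pd(OAc)2 (5 mol%), PPh3 (10 mol%), KOAc, CO (1 atm), DMF, rt → 40 °C; aqueous work-up at pH 4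
Reagents that add atoms: carbon monoxide, [C-]#[O+]; potassium acetate, CC(=O)[O-].[K+]
Why: Hydroxycarbonylation of a vinyl triflate: oxidative addition to zerovalent palladium, CO insertion, capture of the acylpalladium by acetate and hydrolysis of the mixed anhydride; CO insertion is expected to outrun cyclisation onto the neighbouring acrylate, which would have to pass through the disfavoured s-cis ester conformation.

Step 25
Reactants: 38 acrylic acid with acetonide and silyl ether
Product: 39 CNP0460913.1, (1S,6S,7S,8S)-seco-cadinane acid (cadinane numbering): C7 1-carboxyvinyl, C8 (3S)-3,4-dihydroxy-2-methylenebutanoyloxy, C10=CH2, C15 OH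
Conditions: AcOH/THF/H2O (3:1:1), rt → 40 °C
Reagents that add atoms: none
Why: Acid hydrolysis removes the primary allylic silyl ether and the terminal acetonide together; the mildly acidic medium is the one in which the diol ester does not lactonise and the exocyclic alkenes do not migrate.

## Compound list

1 | but-2-yne-1,4-diol | OCC#CCO | starting material
2 | 4-[(tert-butyldimethylsilyl)oxy]but-2-yn-1-ol | CC(C)(C)[Si](C)(C)OCC#CCO | intermediate
3 | cyclic sodium alkenylalanate from 2 | [Na+].COCCO[Al-]1(OCCOC)OCC=C1CO[Si](C)(C)C(C)(C)C | intermediate (not isolated)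
4 | (Z)-4-[(tert-butyldimethylsilyl)oxy]-3-iodobut-2-en-1-ol | OC/C=C(\I)CO[Si](C)(C)C(C)(C)C | intermediate
5 | (Z)-4-[(tert-butyldimethylsilyl)oxy]-3-iodobut-2-enal | O=C/C=C(\I)CO[Si](C)(C)C(C)(C)C | intermediate
6 | 1,3-oxazolidin-2-one | O=C1NCCO1 | starting material
7 | lithium 2-oxo-1,3-oxazolidin-3-ide | [Li+].O=C1[N-]CCO1 | intermediate (not isolated)
8 | 3-(2-bromoacetyl)-1,3-oxazolidin-2-one | O=C(CBr)N1CCOC1=O | intermediate
9 | [2-oxo-2-(2-oxo-1,3-oxazolidin-3-yl)ethyl]triphenylphosphonium bromide | O=C(C[P+](c1ccccc1)(c1ccccc1)c1ccccc1)N1CCOC1=O.[Br-] | intermediate (not isolated)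
10 | 3-[2-(triphenyl-λ5-phosphanylidene)acetyl]-1,3-oxazolidin-2-one | O=C(C=P(c1ccccc1)(c1ccccc1)c1ccccc1)N1CCOC1=O | intermediate
11 | 3-[(2E,4Z)-6-[(tert-butyldimethylsilyl)oxy]-5-iodohexa-2,4-dienoyl]-1,3-oxazolidin-2-one | O=C(/C=C/C=C(\I)CO[Si](C)(C)C(C)(C)C)N1CCOC1=O | intermediate
12 | 4-chlorobutanoyl chloride | ClCCCC(Cl)=O | starting material
13 | 4-chloro-N-methoxy-N-methylbutanamide | CON(C)C(=O)CCCCl | intermediate
14 | 6-chlorohex-1-yn-3-one | C#CC(=O)CCCCl | intermediate
15 | (4-methoxyphenyl)methanol | COc1ccc(CO)cc1 | starting material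
16 | (E)-6-chloro-1-[(4-methoxybenzyl)oxy]hex-1-en-3-one | COc1ccc(CO/C=C/C(=O)CCCCl)cc1 | intermediate
17 | (E)-6-iodo-1-[(4-methoxybenzyl)oxy]hex-1-en-3-one | COc1ccc(CO/C=C/C(=O)CCCI)cc1 | intermediate
18 | [(E)-6-[(4-methoxybenzyl)oxy]-4-oxohex-5-en-1-yl]zinc iodide | COc1ccc(CO/C=C/C(=O)CCC[Zn]I)cc1 | intermediate (not isolated)
19 | 3-[(2E,4E,10E)-5-{[(tert-butyldimethylsilyl)oxy]methyl}-11-[(4-methoxybenzyl)oxy]-9-oxoundeca-2,4,10-trienoyl]-1,3-oxazolidin-2-one | O=C(/C=C/C=C(/CO[Si](C)(C)C(C)(C)C)CCCC(=O)/C=C/OCc1ccc(OC)cc1)N1CCOC1=O | intermediate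
20 | 3-[(2E,4E,8Z,10E)-9-[(tert-butyldimethylsilyl)oxy]-5-{[(tert-butyldimethylsilyl)oxy]methyl}-11-[(4-methoxybenzyl)oxy]undeca-2,4,8,10-tetraenoyl]-1,3-oxazolidin-2-one | COc1ccc(CO/C=C/C(O[Si](C)(C)C(C)(C)C)=C/CC/C(CO[Si](C)(C)C(C)(C)C)=C\C=C\C(=O)N2CCOC2=O)cc1 | intermediate
21 | trans-fused cycloadduct: C7 imide, C8 4-methoxybenzyl ether, C9=C10 silyl enol ether, C15 silyl ether | O=C1OCCN1C(=O)[C@@H]2[C@H]3C=C(CO[Si](C)(C)C(C)(C)C)CC[C@@H]3C(O[Si](C)(C)C(C)(C)C)=C[C@@H]2OCc4ccc(OC)cc4 | intermediate
22 | C10 ketone: C7 imide, C8 4-methoxybenzyl ether, C15 silyl ether | O=C1OCCN1C(=O)[C@@H]2[C@H]3C=C(CO[Si](C)(C)C(C)(C)C)CC[C@@H]3C(=O)C[C@@H]2OCc4ccc(OC)cc4 | intermediate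
23 | C10 methylene imide | O=C1OCCN1C(=O)[C@@H]2[C@H]3C=C(CO[Si](C)(C)C(C)(C)C)CC[C@@H]3C(=C)C[C@@H]2OCc4ccc(OC)cc4 | intermediate
24 | S-ethyl thioester at C7 | CCSC(=O)[C@@H]1[C@H]2C=C(CO[Si](C)(C)C(C)(C)C)CC[C@@H]2C(=C)C[C@@H]1OCc3ccc(OC)cc3 | intermediate
25 | methyl ketone at C7 | CC(=O)[C@@H]1[C@H]2C=C(CO[Si](C)(C)C(C)(C)C)CC[C@@H]2C(=C)C[C@@H]1OCc3ccc(OC)cc3 | intermediate
26 | potassium enolate of 25 (terminal) | [K+].[O-]C(=C)[C@@H]1[C@H]2C=C(CO[Si](C)(C)C(C)(C)C)CC[C@@H]2C(=C)C[C@@H]1OCc3ccc(OC)cc3 | intermediate (not isolated)
27 | enol triflate at C11 with C8 4-methoxybenzyl ether | C=C(OS(=O)(=O)C(F)(F)F)[C@@H]1[C@H]2C=C(CO[Si](C)(C)C(C)(C)C)CC[C@@H]2C(=C)C[C@@H]1OCc3ccc(OC)cc3 | intermediate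
28 | C8 alcohol with enol triflate at C11 | C=C(OS(=O)(=O)C(F)(F)F)[C@@H]1[C@H]2C=C(CO[Si](C)(C)C(C)(C)C)CC[C@@H]2C(=C)C[C@@H]1O | intermediate
29 | methyl 2-[(4S)-2,2-dimethyl-1,3-dioxolan-4-yl]acetate | COC(=O)C[C@H]1COC(C)(C)O1 | starting material
30 | lithium enolate of 29 | [Li+].COC([O-])=C[C@H]1COC(C)(C)O1 | intermediate (not isolated)
31 | methyl 3-(dimethylamino)-2-[(4S)-2,2-dimethyl-1,3-dioxolan-4-yl]propanoate (C2 epimers) | COC(=O)C(CN(C)C)[C@H]1COC(C)(C)O1 | intermediate
32 | trimethylammonium iodide of 31 | COC(=O)C(C[N+](C)(C)C)[C@H]1COC(C)(C)O1.[I-] | intermediate (not isolated)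
33 | methyl 2-[(4S)-2,2-dimethyl-1,3-dioxolan-4-yl]prop-2-enoate | C=C(C(=O)OC)[C@H]1COC(C)(C)O1 | intermediate
34 | 2-[(4S)-2,2-dimethyl-1,3-dioxolan-4-yl]prop-2-enoic acid | C=C(C(=O)O)[C@H]1COC(C)(C)O1 | intermediate
35 | mixed anhydride of 34 with 2,4,6-trichlorobenzoic acid | C=C(C(=O)OC(=O)c1c(Cl)cc(Cl)cc1Cl)[C@H]1COC(C)(C)O1 | intermediate (not isolated)
36 | C8 ester with enol triflate at C11 | C=C(OS(=O)(=O)C(F)(F)F)[C@@H]1[C@H]2C=C(CO[Si](C)(C)C(C)(C)C)CC[C@@H]2C(=C)C[C@@H]1OC(=O)C(=C)[C@H]3COC(C)(C)O3 | intermediate
37 | mixed anhydride of 38 with acetic acid | CC(=O)OC(=O)C(=C)[C@@H]1[C@H]2C=C(CO[Si](C)(C)C(C)(C)C)CC[C@@H]2C(=C)C[C@@H]1OC(=O)C(=C)[C@H]3COC(C)(C)O3 | intermediate (not isolated)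
38 | acrylic acid with acetonide and C15 silyl ether | C=C(C(=O)O)[C@@H]1[C@H]2C=C(CO[Si](C)(C)C(C)(C)C)CC[C@@H]2C(=C)C[C@@H]1OC(=O)C(=C)[C@H]3COC(C)(C)O3 | intermediate
39 | CNP0460913.1 | C=C(C(=O)O)[C@@H]1[C@H]2C=C(CO)CC[C@@H]2C(=C)C[C@@H]1OC(=O)C(=C)[C@H](O)CO | target

## Step count and least certain steps

Total: 25 steps. Longest linear sequence: 16 steps (1, 2, 3, 6, 11, 12, 13, 14, 15, 16, 17, 18, 19, 23, 24, 25).

**Step 13 (key step).**
- Most likely failures: degradation of the silyl dienol ether by the cationic copper complex (ionisation, desilylation or electron transfer) before cycloaddition; a stepwise Mukaiyama–Michael course that erodes endo and facial control; sluggish reaction because the dienoyl conjugation must be broken in the transition state.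
- Fallback: this gives up catalyst control and avoids any Lewis acid. Tetraene 20 is heated in toluene with a trace of Et3N and a radical inhibitor; the thermal intramolecular Diels–Alder reaction of such siloxy dienes is known chemistry and should give the racemic endo cycloadduct, that is 21 together with its enantiomer, the ent-cycloadduct F1. Desilylation as in step 14 then gives the racemic ketone, 22 with the ent-ketone F2, which is resolved by preparative chromatography on a chiral stationary phase. The route is rejoined at 22.

**Step 11.**
- Most likely failures: β-hydride elimination or protodemetallation of the alkyl group; attack on or reduction of the strongly electrophilic iododienoyl imide under the coupling conditions.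
- Fallback: the order of bond formation is changed. The alkylzinc iodide 18 (from 17) is coupled under the same palladium catalysis with the smaller and more reactive iodo enal 5, whose aldehyde is inert to alkylzinc iodides. This gives (2E,8E)-3-{[(tert-butyldimethylsilyl)oxy]methyl}-9-[(4-methoxybenzyl)oxy]-7-oxonona-2,8-dienal F3. A Wittig reaction of F3 with ylide 10 (the vinylogous ester ketone does not react) returns to the route at 19.

**Step 15.**
- Most likely failures: loss of the C8 ether by β-elimination from the C10 ketone, promoted by Lewis-acidic titanium species or by enolisation; epimerisation at C1.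
- Fallback: this replaces steps 14 and 15 and never exposes a C10 ketone. Cycloadduct 21 is treated with CsF and PhNTf2 at low temperature, the enolate being trapped as it forms, to give the C10 enol triflate F4. Negishi coupling with Me3SiCH2ZnCl and Pd(PPh3)4 gives the C10 (trimethylsilyl)methyl allylsilane F5. Brief protodesilylation with CF3CO2H in CH2Cl2 at −20 °C (SE2′, proton to C9) gives the exocyclic alkene and returns to the route at 23.

**Step 18.**
- Most likely failures: enolisation toward C7 in place of the methyl group, leading to epimerisation or E1cB loss of the C8 ether; equilibration of the enolates before trapping.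
- Fallback: no enolate is used. Methyl ketone 25 is condensed with hydrazine to the hydrazone F6, and the Barton vinyl iodide synthesis (I2, tetramethylguanidine) gives the 1-iodovinyl compound F7. Steps 19 and 23 are then run on the iodide, giving the iodovinyl alcohol F8 and the iodovinyl ester F9. Hydroxycarbonylation of F9 under the conditions of step 24 returns to the route at 38.

**Step 24.**
- Most likely failures: Heck-type insertion of the vinylpalladium intermediate into the neighbouring acrylate; slow carbonylation with hydrolysis or reduction of the triflate, on a substrate that already carries every functional group.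
- Fallback: the carboxyl carbon is introduced before the side chain. Enol triflate 27 is carbonylated (Pd(OAc)2, PPh3, CO, Et3N, DMF) in the presence of 2-(trimethylsilyl)ethanol to the 2-(trimethylsilyl)ethyl acrylate F10. DDQ gives the hydroxy ester F11, which is acylated at once with 34 under the conditions of step 23, because a cis γ-hydroxy ester can lactonise, to give the diester F12. (Me2N)3S+ Me3SiF2− in DMF removes the silylethyl ester and the silyl ether to give the acetonide acid F13. Aqueous acetic acid as in step 25 returns to the route at 39.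

## Further compounds

F1 | step 13 | enantiomer of cycloadduct 21 | O=C1OCCN1C(=O)[C@H]2[C@@H]3C=C(CO[Si](C)(C)C(C)(C)C)CC[C@H]3C(O[Si](C)(C)C(C)(C)C)=C[C@H]2OCc4ccc(OC)cc4
F2 | step 13 | enantiomer of ketone 22 | O=C1OCCN1C(=O)[C@H]2[C@@H]3C=C(CO[Si](C)(C)C(C)(C)C)CC[C@H]3C(=O)C[C@H]2OCc4ccc(OC)cc4
F3 | step 11 | (2E,8E)-3-{[(tert-butyldimethylsilyl)oxy]methyl}-9-[(4-methoxybenzyl)oxy]-7-oxonona-2,8-dienal | O=C/C=C(/CO[Si](C)(C)C(C)(C)C)CCCC(=O)/C=C/OCc1ccc(OC)cc1
F4 | step 15 | C10 enol triflate of the cycloadduct series | O=C1OCCN1C(=O)[C@@H]2[C@H]3C=C(CO[Si](C)(C)C(C)(C)C)CC[C@@H]3C(OS(=O)(=O)C(F)(F)F)=C[C@@H]2OCc4ccc(OC)cc4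
F5 | step 15 | C10 (trimethylsilyl)methyl allylsilane | O=C1OCCN1C(=O)[C@@H]2[C@H]3C=C(CO[Si](C)(C)C(C)(C)C)CC[C@@H]3C(C[Si](C)(C)C)=C[C@@H]2OCc4ccc(OC)cc4
F6 | step 18 | hydrazone of methyl ketone 25 | NN=C(C)[C@@H]1[C@H]2C=C(CO[Si](C)(C)C(C)(C)C)CC[C@@H]2C(=C)C[C@@H]1OCc3ccc(OC)cc3
F7 | step 18 | 1-iodovinyl compound with C8 4-methoxybenzyl ether | C=C(I)[C@@H]1[C@H]2C=C(CO[Si](C)(C)C(C)(C)C)CC[C@@H]2C(=C)C[C@@H]1OCc3ccc(OC)cc3
F8 | step 18 | 1-iodovinyl C8 alcohol | C=C(I)[C@@H]1[C@H]2C=C(CO[Si](C)(C)C(C)(C)C)CC[C@@H]2C(=C)C[C@@H]1O
F9 | step 18 | 1-iodovinyl C8 ester | C=C(I)[C@@H]1[C@H]2C=C(CO[Si](C)(C)C(C)(C)C)CC[C@@H]2C(=C)C[C@@H]1OC(=O)C(=C)[C@H]3COC(C)(C)O3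
F10 | step 24 | 2-(trimethylsilyl)ethyl acrylate with C8 4-methoxybenzyl ether | C=C(C(=O)OCC[Si](C)(C)C)[C@@H]1[C@H]2C=C(CO[Si](C)(C)C(C)(C)C)CC[C@@H]2C(=C)C[C@@H]1OCc3ccc(OC)cc3
F11 | step 24 | 2-(trimethylsilyl)ethyl acrylate with free C8 hydroxyl | C=C(C(=O)OCC[Si](C)(C)C)[C@@H]1[C@H]2C=C(CO[Si](C)(C)C(C)(C)C)CC[C@@H]2C(=C)C[C@@H]1O
F12 | step 24 | diester: 2-(trimethylsilyl)ethyl acrylate and C8 side-chain ester | C=C(C(=O)OCC[Si](C)(C)C)[C@@H]1[C@H]2C=C(CO[Si](C)(C)C(C)(C)C)CC[C@@H]2C(=C)C[C@@H]1OC(=O)C(=C)[C@H]3COC(C)(C)O3
F13 | step 24 | acetonide acid with free C15 hydroxyl | C=C(C(=O)O)[C@@H]1[C@H]2C=C(CO)CC[C@@H]2C(=C)C[C@@H]1OC(=O)C(=C)[C@H]3COC(C)(C)O3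
A1 | alternative 1 | 4-{3-[5-oxo-2,5-dihydrofuran-2-yl]prop-1-en-2-yl}cyclohex-1-ene-1-carbaldehyde (butenolide enal) | O=CC1=CC[C@H](CC1)C(=C)C[C@H]1C=CC(=O)O1
A2 | alternative 1 | tricyclic lactone enal | O=C1C[C@@H]2[C@H]3C=C(C=O)CC[C@@H]3C(=C)C[C@@H]2O1
A3 | alternative 2 | methyl (Z)-2-(bromomethyl)-3-[trans-6-(4-oxobut-1-en-2-yl)-3-{[(tert-butyldimethylsilyl)oxy]methyl}cyclohex-2-en-1-yl]prop-2-enoate | O=CCC(=C)[C@H]1CCC(CO[Si](C)(C)C(C)(C)C)=C[C@@H]1/C=C(\CBr)C(=O)OC
A4 | alternative 2 | cis-fused α-methylene-γ-butyrolactone on the trans-decalin | C=C1[C@@H]2[C@H]3C=C(CO[Si](C)(C)C(C)(C)C)CC[C@@H]3C(=C)C[C@@H]2OC1=O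
A5 | alternative 3 | di-tert-butyl 2-{1-[(4-methoxybenzyl)oxy]-4-oxobutan-2-yl}malonate | O=CC[C@H](COCc1ccc(OC)cc1)C(C(=O)OC(C)(C)C)C(=O)OC(C)(C)C
A6 | alternative 3 | (E)-3-methyl-1-nitrobuta-1,3-diene | C=C(C)/C=C/[N+](=O)[O-]
A7 | alternative 3 | ethyl 2-(diethoxyphosphoryl)prop-2-enoate | C=C(C(=O)OCC)P(=O)(OCC)OCC
A8 | alternative 3 | nitrocyclohexene ester (ring B with C1 isopropenyl and the C7 side chain) | CC(C)(C)OC(=O)C(C(=O)OC(C)(C)C)[C@@H](COCc1ccc(OC)cc1)[C@H]1C=C(C(=O)OCC)C[C@@H]([N+](=O)[O-])[C@@H]1C(C)=C
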